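**Plan**

- Lettering: rings A–F follow the SMILES order (A = 2,4,6-trihydroxyphenoxy end, F = 3,4,5-trihydroxyphenyl end). In ring D, D1 bears the C–O–D oxygen, D2 is the CH, D3–D5 bear OH and D6 bears the D–O–E oxygen.
- Cuts: the sixteen O–CH3 bonds come off last. Before that, F–O–E is cut (Ullmann), then D–O–E (SNAr, with a Dakin oxidation unveiling the E oxygen). Ring D is cut at D2–D3 and traced to a squarate C4O4 unit plus an α-aryloxyvinyl C2 unit, so the hindered C–O–D ether becomes a vinyl ether made from trichloroethylene. Finally B–O–C (SNAr/Dakin) and A–O–B (Ullmann/Dakin).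
- Forward order: A–B, then the A–B–C phenol; dichlorovinyl ether, ynol ether, α-stannyl enol ether, squarate adduct, silyl ether; thermolysis creates ring D; then ring E, ring F and demethylation.
- Enabling feature: ring D has five contiguous oxygenated carbons and one CH. D3–D6 with their four oxygens are the squarate carbons; D1 and D2 are the vinyl carbons (C–OAr and CH2).
- Stereochemistry: the target has no stereogenic element, so no asymmetric step is needed. The only stereocentre on the route is the carbinol carbon of the squarate adduct; it is made racemic and becomes the aromatic carbon D6.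

Key step: step 11

Abbreviation: ArABC = 2,6-dimethoxy-4-[2,3,4-trimethoxy-6-(2,4,6-trimethoxyphenoxy)phenoxy]phenyl, i.e. permethylated rings A–B–C, attached through the ring C carbon that lies between its two methoxy groups.

**Route**

Step 1
Reactants: 1 5-bromo-1,2,3-trimethoxybenzene
Product: 2 6-bromo-2,3,4-trimethoxybenzaldehyde
Conditions: Cl2CHOMe (1.5 equiv), TiCl4 (2.2 equiv), CH2Cl2, 0 °C to rt; ice/1 M HCl
Reagents that add atoms: dichloromethyl methyl ether, COC(Cl)Cl (formyl carbon); water, O (carbonyl oxygen)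
Why: Rieche formylation attacks the only free ring position type (ortho to Br and OMe, para to OMe; the two are equivalent by symmetry), so a single aldehyde should result after hydrolysis of the α-chloro ether.

Step 2
Reactants: 2 6-bromo-2,3,4-trimethoxybenzaldehyde; 3 2,4,6-trimethoxyphenol
Product: 4 2,3,4-trimethoxy-6-(2,4,6-trimethoxyphenoxy)benzaldehyde (A–B aldehyde)
Conditions: CuI (10 mol %), picolinic acid (20 mol %), K3PO4 (2 equiv), DMSO, 90 °C, Ar
Reagents that add atoms: none
Why: Copper-catalysed Ullmann diaryl ether coupling under ligand conditions that tolerate di-ortho-substituted phenols, helped here by the ortho-formyl group activating the C–Br bond; polymethoxyphenol/bromoarene Ullmann couplings are the classical entry to permethylated phlorotannins.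

Step 3
Reactants: 4 A–B aldehyde
Product: 6 2,3,4-trimethoxy-6-(2,4,6-trimethoxyphenoxy)phenol (A–B phenol), via aryl formate 5 (not isolated)
Conditions: mCPBA (1.3 equiv), CH2Cl2, 0 °C to rt; aq. NaHCO3 wash; K2CO3 (cat.), MeOH, rt
Reagents that add atoms: 3-chloroperbenzoic acid, OOC(=O)c1cccc(Cl)c1
Why: Dakin-type Baeyer–Villiger oxidation, in which the electron-rich aryl group (ortho-OMe, ortho-OAr, para-OMe) migrates in preference to hydride and the resulting formate is methanolysed in the same flask.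

Step 4
Reactants: 6 A–B phenol; 7 4-fluoro-2,6-dimethoxybenzaldehyde
Product: 8 ArABC–CHO, 2,6-dimethoxy-4-[2,3,4-trimethoxy-6-(2,4,6-trimethoxyphenoxy)phenoxy]benzaldehyde
Conditions: Cs2CO3 (1.5 equiv), DMSO, 110 °C, Ar
Reagents that add atoms: none
Why: SNAr displacement of the fluoride para to the formyl group by the caesium phenoxide; the Meisenheimer charge sits on carbons that do not carry the methoxy groups, so the aldehyde remains an effective activator and no metal is needed for this hindered phenol.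

Step 5
Reactants: 8 ArABC–CHO
Product: 10 ArABC–OH, 2,6-dimethoxy-4-[2,3,4-trimethoxy-6-(2,4,6-trimethoxyphenoxy)phenoxy]phenol (A–B–C phenol), via aryl formate 9 (not isolated)
Conditions: mCPBA (1.3 equiv), CH2Cl2, 0 °C to rt; aq. NaHCO3 wash; K2CO3 (cat.), MeOH, rt
Reagents that add atoms: 3-chloroperbenzoic acid, OOC(=O)c1cccc(Cl)c1
Why: Dakin-type Baeyer–Villiger oxidation of a 2,6-dimethoxy-4-aryloxybenzaldehyde, a substrate class in which aryl migration is strongly favoured, followed by formate methanolysis.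

Step 6
Reactants: 10 ArABC–OH; 11 trichloroethylene
Product: 13 (E)-1,2-dichlorovinyl ArABC ether, via dichloroacetylene 12 (not isolated)
Conditions: K2CO3 (3 equiv), 11 (2 equiv), DMF, 70 °C
Reagents that add atoms: none
Why: Base converts trichloroethylene into dichloroacetylene, to which the phenoxide adds in anti fashion to give the (E)-dichlorovinyl ether; this small linear electrophile is indifferent to the two ortho-methoxy groups that would hamper an arylation of the same oxygen.

Step 7
Reactants: 13 (E)-1,2-dichlorovinyl ArABC ether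
Product: 16 ethynyl ArABC ether (aryl ynol ether), via chloroethynyl ether 14 (not isolated), via lithium acetylide 15 (not isolated)
Conditions: n-BuLi (2.3 equiv), THF, −78 to −40 °C; MeOH, −78 °C; rapid filtration through basic alumina
Reagents that add atoms: none
Why: β-Elimination of HCl followed by chlorine–lithium exchange (the established dichlorovinyl ether route to ynol ethers) gives the lithium aryloxyacetylide, which is protonated cold; at −78 °C this is far faster than ortho-lithiation of the methoxyarenes.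

Step 8
Reactants: 16 ethynyl ArABC ether
Product: 17 tributyl[1-(ArABC-oxy)vinyl]stannane
Conditions: Bu3SnH (1.2 equiv), Pd(PPh3)4 (2 mol %), THF, 0 °C to rt; Et3N-deactivated silica
Reagents that add atoms: tributyltin hydride, CCCC[SnH](CCCC)CCCC
Why: Palladium(0)-catalysed syn-hydrostannylation of a heteroatom-substituted terminal alkyne places tin on the oxygen-bearing carbon, which should give the 1,1-disubstituted α-stannyl enol ether.

Step 9
Reactants: 17 tributyl[1-(ArABC-oxy)vinyl]stannane; 18 dimethyl squarate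
Product: 20 racemic 4-hydroxy-2,3-dimethoxy-4-[1-(ArABC-oxy)vinyl]cyclobut-2-en-1-one, via 1-aryloxyvinyllithium 19 (not isolated)
Conditions: n-BuLi (1.05 equiv), THF, −78 °C; cannulation into 18 (1.2 equiv), THF, −78 °C; sat. aq. NH4Cl, −78 °C
Reagents that add atoms: none
Why: Tin–lithium exchange of an α-oxyvinylstannane is fast at −78 °C and outruns ring lithiation, and the vinyllithium adds 1,2 to one carbonyl of the squarate ester (inverse addition prevents double addition); the new carbinol stereocentre forms as a racemate, which is of no consequence.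

Step 10
Reactants: 20 racemic 4-hydroxycyclobutenone
Product: 21 racemic 4-(tert-butyldimethylsilyloxy)-2,3-dimethoxy-4-[1-(ArABC-oxy)vinyl]cyclobut-2-en-1-one
Conditions: TBSOTf (1.5 equiv), 2,6-lutidine (3 equiv), CH2Cl2, −78 to 0 °C
Reagents that add atoms: tert-butyldimethylsilyl triflate, CC(C)(C)[Si](C)(C)OS(=O)(=O)C(F)(F)F
Why: Silyl triflate/lutidine silylation of a tertiary alcohol; the silyl ether blocks furanone formation from the later ketene and marks the carbinol-derived oxygen (future D6–O) so that the two ring D hydroxyls are distinguished by connectivity and not by hindrance.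

Step 11
Reactants: 21 racemic silyl ether
Product: 24 4-(tert-butyldimethylsilyloxy)-2,3-dimethoxy-5-(ArABC-oxy)phenol (A–B–C–D tetramer; D3–OH free and D6–OTBS), via dienylketene 22 (not isolated), via cyclohexadienone 23 (not isolated)
Conditions: degassed toluene (0.01 M), 110 °C, Ar
Reagents that add atoms: none
Why: Heating cleaves the C1–C4 bond of the cyclobutenone by conrotatory 4π electrocyclic opening to the dienylketene 22, a 6π electrocyclisation then joins the vinyl CH2 carbon to the ketene carbon (the D2–D3 bond), and the cyclohexa-2,4-dienone 23 enolises to the phenol 24. The closest known reaction is the Moore rearrangement of 4-alkenyl-4-hydroxy- or 4-siloxycyclobutenones derived from squarate esters into hydroquinones and their mono-ethers. Ring D closes as a six-membered carbocycle by thermal disrotatory 6π electrocyclisation of the ketene C=C, the former ring C=C and the vinyl C=C. No stereocentre is created; the racemic carbinol carbon becomes aromatic D6. The step needs the vinyl group to rotate inward, which the outward preference of the siloxy donor secures, and since ring opening is reversible any wrongly opened ketene returns to 21. It also needs the two hydroquinone oxygens kept apart, which the silyl group on the carbinol-derived oxygen secures, while dilute, oxygen-free, aprotic conditions prevent ketene trapping and quinone formation and the methoxy-blocked ortho positions of ring C rule out closure onto that arene.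

Step 12
Reactants: 24 mono-silylated hydroquinone
Product: 25 tert-butyldimethyl[2,3,4-trimethoxy-6-(ArABC-oxy)phenoxy]silane
Conditions: MeI (3 equiv), K2CO3 (2 equiv), acetone, rt
Reagents that add atoms: iodomethane, CI
Why: Williamson methylation of the only free phenol (D3–OH, one ortho substituent) under mild heterogeneous base in an aprotic solvent, which should leave the hindered aryl silyl ether intact.

Step 13
Reactants: 25 silyl ether; 7 4-fluoro-2,6-dimethoxybenzaldehyde
Product: 27 2,6-dimethoxy-4-[2,3,4-trimethoxy-6-(ArABC-oxy)phenoxy]benzaldehyde (A–B–C–D–E aldehyde), via caesium phenoxide 26 (not isolated)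
Conditions: CsF (2 equiv), 7 (1.5 equiv), DMSO, 100 °C, Ar
Reagents that add atoms: none
Why: One-pot desilylative SNAr, in which fluoride cleaves the aryl silyl ether to the caesium phenoxide and this displaces the para-fluoride of the aldehyde as in step 4, the fluoride released by the substitution sustaining the desilylation.

Step 14
Reactants: 27 A–B–C–D–E aldehyde
Product: 29 2,6-dimethoxy-4-[2,3,4-trimethoxy-6-(ArABC-oxy)phenoxy]phenol (A–B–C–D–E phenol), via aryl formate 28 (not isolated)
Conditions: mCPBA (1.3 equiv), CH2Cl2, 0 °C to rt; aq. NaHCO3 wash; K2CO3 (cat.), MeOH, rt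
Reagents that add atoms: 3-chloroperbenzoic acid, OOC(=O)c1cccc(Cl)c1
Why: Third use of the Dakin-type Baeyer–Villiger oxidation/methanolysis on the same 2,6-dimethoxy-4-aryloxybenzaldehyde motif as in step 5.

Step 15
Reactants: 29 A–B–C–D–E phenol; 30 5-iodo-1,2,3-trimethoxybenzene
Product: 31 hexadeca-O-methyl ether of the target (permethylated A–B–C–D–E–F hexamer)
Conditions: CuI (20 mol %), picolinic acid (40 mol %), K3PO4 (2 equiv), DMSO, 100 °C, Ar
Reagents that add atoms: none
Why: Copper-catalysed Ullmann coupling of a 2,6-dimethoxyphenol with an unhindered aryl iodide, the same bond type as in step 2 and one for which the picolinic acid ligand system is suited to di-ortho-substituted phenols.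

Step 16
Reactants: 31 hexadeca-O-methyl ether
Product: 32 CNP0218077.0 (target)
Conditions: BBr3 (40 equiv, 1 M in CH2Cl2), CH2Cl2, −78 °C to rt, Ar; degassed H2O, 0 °C; Sephadex LH-20 under Ar
Reagents that add atoms: none
Why: Boron tribromide cleaves all sixteen aryl methyl ethers (bromide attack at the methyl group of the boron-complexed ether) and leaves diaryl ether bonds untouched; an oxygen-free acidic work-up should protect the pyrogallol-type rings B, D and F.

**Compound list**

1 | 5-bromo-1,2,3-trimethoxybenzene | COc1cc(Br)cc(OC)c1OC | starting material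
2 | 6-bromo-2,3,4-trimethoxybenzaldehyde | COc1cc(Br)c(C=O)c(OC)c1OC | intermediate
3 | 2,4,6-trimethoxyphenol | COc1cc(OC)c(O)c(OC)c1 | starting material
4 | 2,3,4-trimethoxy-6-(2,4,6-trimethoxyphenoxy)benzaldehyde | COc1cc(OC)c(Oc2cc(OC)c(OC)c(OC)c2C=O)c(OC)c1 | intermediate
5 | 2,3,4-trimethoxy-6-(2,4,6-trimethoxyphenoxy)phenyl formate | COc1cc(OC)c(Oc2cc(OC)c(OC)c(OC)c2OC=O)c(OC)c1 | intermediate
6 | 2,3,4-trimethoxy-6-(2,4,6-trimethoxyphenoxy)phenol | COc1cc(OC)c(Oc2cc(OC)c(OC)c(OC)c2O)c(OC)c1 | intermediate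
7 | 4-fluoro-2,6-dimethoxybenzaldehyde | COc1cc(F)cc(OC)c1C=O | starting material
8 | ArABC–CHO, 2,6-dimethoxy-4-[2,3,4-trimethoxy-6-(2,4,6-trimethoxyphenoxy)phenoxy]benzaldehyde | COc1cc(OC)c(Oc2cc(OC)c(OC)c(OC)c2Oc2cc(OC)c(C=O)c(OC)c2)c(OC)c1 | intermediate
9 | ArABC formate | COc1cc(OC)c(Oc2cc(OC)c(OC)c(OC)c2Oc2cc(OC)c(OC=O)c(OC)c2)c(OC)c1 | intermediate
10 | ArABC–OH, 2,6-dimethoxy-4-[2,3,4-trimethoxy-6-(2,4,6-trimethoxyphenoxy)phenoxy]phenol | COc1cc(OC)c(Oc2cc(OC)c(OC)c(OC)c2Oc2cc(OC)c(O)c(OC)c2)c(OC)c1 | intermediate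
11 | trichloroethylene | ClC=C(Cl)Cl | starting material
12 | dichloroacetylene | ClC#CCl | intermediate
13 | (E)-1,2-dichlorovinyl ArABC ether | COc1cc(OC)c(Oc2cc(OC)c(OC)c(OC)c2Oc2cc(OC)c(O/C(Cl)=C\Cl)c(OC)c2)c(OC)c1 | intermediate
14 | chloroethynyl ArABC ether | COc1cc(OC)c(Oc2cc(OC)c(OC)c(OC)c2Oc2cc(OC)c(OC#CCl)c(OC)c2)c(OC)c1 | intermediate
15 | lithium (ArABC-oxy)acetylide | COc1cc(OC)c(Oc2cc(OC)c(OC)c(OC)c2Oc2cc(OC)c(OC#C[Li])c(OC)c2)c(OC)c1 | intermediate
16 | ethynyl ArABC ether | COc1cc(OC)c(Oc2cc(OC)c(OC)c(OC)c2Oc2cc(OC)c(OC#C)c(OC)c2)c(OC)c1 | intermediate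
17 | tributyl[1-(ArABC-oxy)vinyl]stannane | COc1cc(OC)c(Oc2cc(OC)c(OC)c(OC)c2Oc2cc(OC)c(OC(=C)[Sn](CCCC)(CCCC)CCCC)c(OC)c2)c(OC)c1 | intermediate
18 | dimethyl squarate | COC1=C(OC)C(=O)C1=O | starting material
19 | 1-(ArABC-oxy)vinyllithium | COc1cc(OC)c(Oc2cc(OC)c(OC)c(OC)c2Oc2cc(OC)c(OC(=C)[Li])c(OC)c2)c(OC)c1 | intermediate
20 | racemic 4-hydroxy-2,3-dimethoxy-4-[1-(ArABC-oxy)vinyl]cyclobut-2-en-1-one | COc1cc(OC)c(Oc2cc(OC)c(OC)c(OC)c2Oc2cc(OC)c(OC(=C)C3(O)C(=O)C(OC)=C3OC)c(OC)c2)c(OC)c1 | intermediate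
21 | racemic 4-(tert-butyldimethylsilyloxy)-2,3-dimethoxy-4-[1-(ArABC-oxy)vinyl]cyclobut-2-en-1-one | COc1cc(OC)c(Oc2cc(OC)c(OC)c(OC)c2Oc2cc(OC)c(OC(=C)C3(O[Si](C)(C)C(C)(C)C)C(=O)C(OC)=C3OC)c(OC)c2)c(OC)c1 | intermediate
22 | (3Z)-5-(ArABC-oxy)-4-(tert-butyldimethylsilyloxy)-2,3-dimethoxyhexa-1,3,5-trien-1-one (dienylketene) | COc1cc(OC)c(Oc2cc(OC)c(OC)c(OC)c2Oc2cc(OC)c(OC(=C)/C(O[Si](C)(C)C(C)(C)C)=C(OC)\C(OC)=C=O)c(OC)c2)c(OC)c1 | intermediate
23 | 5-(ArABC-oxy)-4-(tert-butyldimethylsilyloxy)-2,3-dimethoxycyclohexa-2,4-dien-1-one | COc1cc(OC)c(Oc2cc(OC)c(OC)c(OC)c2Oc2cc(OC)c(OC3=C(O[Si](C)(C)C(C)(C)C)C(OC)=C(OC)C(=O)C3)c(OC)c2)c(OC)c1 | intermediate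
24 | 4-(tert-butyldimethylsilyloxy)-2,3-dimethoxy-5-(ArABC-oxy)phenol | COc1cc(OC)c(Oc2cc(OC)c(OC)c(OC)c2Oc2cc(OC)c(Oc3cc(O)c(OC)c(OC)c3O[Si](C)(C)C(C)(C)C)c(OC)c2)c(OC)c1 | intermediate
25 | tert-butyldimethyl[2,3,4-trimethoxy-6-(ArABC-oxy)phenoxy]silane | COc1cc(OC)c(Oc2cc(OC)c(OC)c(OC)c2Oc2cc(OC)c(Oc3cc(OC)c(OC)c(OC)c3O[Si](C)(C)C(C)(C)C)c(OC)c2)c(OC)c1 | intermediate
26 | caesium 2,3,4-trimethoxy-6-(ArABC-oxy)phenoxide | [Cs+].COc1cc(OC)c(Oc2cc(OC)c(OC)c(OC)c2Oc2cc(OC)c(Oc3cc(OC)c(OC)c(OC)c3[O-])c(OC)c2)c(OC)c1 | intermediate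
27 | 2,6-dimethoxy-4-[2,3,4-trimethoxy-6-(ArABC-oxy)phenoxy]benzaldehyde | COc1cc(OC)c(Oc2cc(OC)c(OC)c(OC)c2Oc2cc(OC)c(Oc3cc(OC)c(OC)c(OC)c3Oc3cc(OC)c(C=O)c(OC)c3)c(OC)c2)c(OC)c1 | intermediate
28 | 2,6-dimethoxy-4-[2,3,4-trimethoxy-6-(ArABC-oxy)phenoxy]phenyl formate | COc1cc(OC)c(Oc2cc(OC)c(OC)c(OC)c2Oc2cc(OC)c(Oc3cc(OC)c(OC)c(OC)c3Oc3cc(OC)c(OC=O)c(OC)c3)c(OC)c2)c(OC)c1 | intermediate
29 | 2,6-dimethoxy-4-[2,3,4-trimethoxy-6-(ArABC-oxy)phenoxy]phenol | COc1cc(OC)c(Oc2cc(OC)c(OC)c(OC)c2Oc2cc(OC)c(Oc3cc(OC)c(OC)c(OC)c3Oc3cc(OC)c(O)c(OC)c3)c(OC)c2)c(OC)c1 | intermediate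
30 | 5-iodo-1,2,3-trimethoxybenzene | COc1cc(I)cc(OC)c1OC | starting material
31 | hexadeca-O-methyl ether of the target | COc1cc(OC)c(Oc2cc(OC)c(OC)c(OC)c2Oc2cc(OC)c(Oc3cc(OC)c(OC)c(OC)c3Oc3cc(OC)c(Oc4cc(OC)c(OC)c(OC)c4)c(OC)c3)c(OC)c2)c(OC)c1 | intermediate
32 | CNP0218077.0 | Oc1cc(O)c(Oc2cc(O)c(O)c(O)c2Oc2cc(O)c(Oc3cc(O)c(O)c(O)c3Oc3cc(O)c(Oc4cc(O)c(O)c(O)c4)c(O)c3)c(O)c2)c(O)c1 | target

**Summary**

Total step count: 16. Longest linear sequence: 16 steps (1 to 32); every other building block is purchased.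

**Steps most likely to fail**

1. Step 9. The 1-aryloxyvinyllithium is a carbenoid with a fair leaving group on the metallated carbon; it may lose aryloxide or pick up a ring proton before it reaches the squarate. The fallback sets out from 13 and replaces the sp2 carbanion by a robust acetylide.
   - Compound 13 is treated with n-BuLi as in step 7, but the lithium acetylide 15 is not protonated. It is cannulated into dimethyl squarate 18 at −78 °C and the alkoxide is trapped with methyl triflate, which should give racemic 2,3,4-trimethoxy-4-[(ArABC-oxy)ethynyl]cyclobut-2-en-1-one F1.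
   - Lindlar semihydrogenation (H2, Pd/CaCO3–Pb, quinoline, EtOAc) should give racemic 2,3,4-trimethoxy-4-[(Z)-2-(ArABC-oxy)vinyl]cyclobut-2-en-1-one F2.
   - Thermolysis in degassed toluene at 110 °C should open F2 to the dienylketene (3Z,5Z)-6-(ArABC-oxy)-2,3,4-trimethoxyhexa-1,3,5-trien-1-one F3. This closes, now through the aryloxy-bearing vinyl carbon, to 6-(ArABC-oxy)-2,3,4-trimethoxycyclohexa-2,4-dien-1-one F4, which enolises to 2,3,4-trimethoxy-6-(ArABC-oxy)phenol F5.
   - Because the 2,3-dimethoxyhydroquinone core is symmetric, this variant puts the free hydroxyl directly at D6 and a methyl ether at D3. F5 with 7 and Cs2CO3 in DMSO at 110 °C (as in step 4) comes back to the route at 27, so steps 10–13 are bypassed.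

2. Step 8. Tin may be delivered to the terminal carbon, or the ynol ether may oligomerise on palladium. The fallback sets out from 16.
   - HBr generated in situ (TMSBr, MeOH, CH2Cl2, −78 °C) adds in the Markovnikov sense, since protonation at the terminal carbon gives the oxygen-stabilised cation. This should give 1-bromovinyl ArABC ether F6.
   - Bromine–lithium exchange (t-BuLi, 2 equiv, THF, −78 °C) gives 19, which is added to 18 and quenched as in step 9. The fallback comes back to the route at 20.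

3. Step 15. Ligand exchange and reductive elimination at copper may be slow between a di-ortho-substituted phenoxide and an electron-rich aryl iodide, leading to hydrodehalogenation and unreacted phenol. The fallback sets out from 29 and changes the aryl donor and the copper manifold: Chan–Lam oxidative coupling with (3,4,5-trimethoxyphenyl)boronic acid (Cu(OAc)2, pyridine, 4 Å MS, CH2Cl2, air, rt) forms the same C–O bond at room temperature. It comes back to the route at 31 and makes no new compound.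

Further compounds
F1 | step 9 | racemic 2,3,4-trimethoxy-4-[(ArABC-oxy)ethynyl]cyclobut-2-en-1-one | COc1cc(OC)c(Oc2cc(OC)c(OC)c(OC)c2Oc2cc(OC)c(OC#CC3(OC)C(=O)C(OC)=C3OC)c(OC)c2)c(OC)c1
F2 | step 9 | racemic 2,3,4-trimethoxy-4-[(Z)-2-(ArABC-oxy)vinyl]cyclobut-2-en-1-one | COc1cc(OC)c(Oc2cc(OC)c(OC)c(OC)c2Oc2cc(OC)c(O/C=C\C3(OC)C(=O)C(OC)=C3OC)c(OC)c2)c(OC)c1
F3 | step 9 | (3Z,5Z)-6-(ArABC-oxy)-2,3,4-trimethoxyhexa-1,3,5-trien-1-one | COc1cc(OC)c(Oc2cc(OC)c(OC)c(OC)c2Oc2cc(OC)c(O/C=C\C(OC)=C(OC)/C(OC)=C=O)c(OC)c2)c(OC)c1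
F4 | step 9 | racemic 6-(ArABC-oxy)-2,3,4-trimethoxycyclohexa-2,4-dien-1-one | COc1cc(OC)c(Oc2cc(OC)c(OC)c(OC)c2Oc2cc(OC)c(OC3C=C(OC)C(OC)=C(OC)C3=O)c(OC)c2)c(OC)c1
F5 | step 9 | 2,3,4-trimethoxy-6-(ArABC-oxy)phenol | COc1cc(OC)c(Oc2cc(OC)c(OC)c(OC)c2Oc2cc(OC)c(Oc3cc(OC)c(OC)c(OC)c3O)c(OC)c2)c(OC)c1
F6 | step 8 | 1-bromovinyl ArABC ether | COc1cc(OC)c(Oc2cc(OC)c(OC)c(OC)c2Oc2cc(OC)c(OC(Br)=C)c(OC)c2)c(OC)c1
F0 | step 15 | none | none
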